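**Retrosynthetic overview** (germacrane numbering)
1. The ten-membered ring is closed last by RCM, forming the cis (Z) C4=C5 olefin on a triene that already carries the trans-fused α-methylene-γ-lactone, the 1,10-epoxide and both esters.
2. The C8 ester comes from Mitsunobu inversion of the 8α-carbinol with (2S,3S)-epoxyangelic acid (methyl angelate → Sharpless epoxidation → oxidation).
3. The C7–C8 bond and the α-methylene lactone come from a zinc Barbier allylation of a β,γ-epoxy aldehyde with an enantiopure 3-(bromomethyl)-5-propenylbutenolide.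
4. Epoxy aldehyde: Still–Gennari Z-olefination, Sharpless epoxidation (sets C1 and C10), acetylation, desilylation, oxidation. Butenolide: Sharpless kinetic resolution of hexa-1,4-dien-3-ol (sets C6), acylation, RCM.
5. Ring order: butenolide (RCM), then its conversion into the α-methylene-γ-lactone in the Barbier step, then the ten-membered carbocycle (RCM); both oxiranes are made on acyclic allylic alcohols.

Assumption: 4-methylpent-4-en-1-ol, racemic (E)-hexa-1,4-dien-3-ol, methyl angelate, 2-(bromomethyl)acrylic acid, the Still–Gennari phosphonoacetate and tert-butyl(2-iodoethoxy)dimethylsilane are taken as catalogue chemicals.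

**Route**

Step 1
Reactants: 1 4-methylpent-4-en-1-ol
Product: 2 4-methylpent-4-enal
Conditions: DMP, CH2Cl2, 0 °C → rt
Reagents that add atoms: none
Why: Dess–Martin oxidation stops at the aldehyde under neutral conditions and leaves the 1,1-disubstituted alkene alone; no stereocentre is formed.

Step 2
Reactants: 3 methyl 2-[bis(2,2,2-trifluoroethoxy)phosphoryl]acetate + 4 tert-butyl(2-iodoethoxy)dimethylsilane
Product: 6 methyl 2-[bis(2,2,2-trifluoroethoxy)phosphoryl]-4-[(tert-butyldimethylsilyl)oxy]butanoate (racemic), via sodium phosphonoacetate carbanion 5 (not isolated)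
Conditions: NaH, DMF, 0 °C; then 4, rt
Reagents that add atoms: none
Why: SN2 C-alkylation of the stabilised phosphonoacetate carbanion by an unhindered primary iodide gives the α-branched Still–Gennari reagent; its α-centre is racemic and disappears in the next step.

Step 3
Reactants: 6 methyl 2-[bis(2,2,2-trifluoroethoxy)phosphoryl]-4-[(tert-butyldimethylsilyl)oxy]butanoate + 2 4-methylpent-4-enal
Product: 8 methyl (2Z)-2-[2-[(tert-butyldimethylsilyl)oxy]ethyl]-6-methylhepta-2,6-dienoate, via potassium phosphonate carbanion 7 (not isolated)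
Conditions: KHMDS, 18-crown-6, THF, −78 °C; then 2
Reagents that add atoms: none
Why: In the Still–Gennari variant of the Horner–Wadsworth–Emmons olefination the electron-poor phosphonate eliminates fast from the kinetic adduct, so the ester ends up cis to the chain (Z), the geometry that later places C14 and C2 on the same side of the epoxide.

Step 4
Reactants: 8 methyl (2Z)-2-[2-[(tert-butyldimethylsilyl)oxy]ethyl]-6-methylhepta-2,6-dienoate
Product: 10 (2Z)-2-[2-[(tert-butyldimethylsilyl)oxy]ethyl]-6-methylhepta-2,6-dien-1-ol, via Z-dienal 9 (not isolated)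
Conditions: DIBAL-H (2.5 equiv), CH2Cl2, −78 → 0 °C; Rochelle salt
Reagents that add atoms: none
Why: DIBAL-H 1,2-reduction of the enoate gives the allylic alcohol without touching the silyl ether or the Z geometry.

Step 5
Reactants: 10 (2Z)-2-[2-[(tert-butyldimethylsilyl)oxy]ethyl]-6-methylhepta-2,6-dien-1-ol
Product: 11 [(2S,3R)-2-[2-[(tert-butyldimethylsilyl)oxy]ethyl]-3-(3-methylbut-3-en-1-yl)oxiran-2-yl]methanol
Conditions: Ti(OiPr)4 (10 mol %), L-(+)-DET (12 mol %), TBHP, 4 Å MS, CH2Cl2, −20 °C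
Reagents that add atoms: tert-butyl hydroperoxide CC(C)(C)OO
Why: In the Sharpless asymmetric epoxidation the titanium tartrate oxidises only the allylic-alcohol olefin; L-(+)-DET selects the face that gives C10 (S) and C1 (R), and the Z geometry fixes their cis relationship.

Step 6
Reactants: 11 [(2S,3R)-2-[2-[(tert-butyldimethylsilyl)oxy]ethyl]-3-(3-methylbut-3-en-1-yl)oxiran-2-yl]methanol
Product: 12 [(2S,3R)-2-[2-[(tert-butyldimethylsilyl)oxy]ethyl]-3-(3-methylbut-3-en-1-yl)oxiran-2-yl]methyl acetate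
Conditions: Ac2O, pyridine, DMAP (cat.), CH2Cl2, 0 °C
Reagents that add atoms: acetic anhydride CC(=O)OC(C)=O
Why: DMAP-catalysed acylation of the primary alcohol installs the C14 acetate under conditions that do not open the epoxide.

Step 7
Reactants: 12 [(2S,3R)-2-[2-[(tert-butyldimethylsilyl)oxy]ethyl]-3-(3-methylbut-3-en-1-yl)oxiran-2-yl]methyl acetate
Product: 13 [(2S,3R)-2-(2-hydroxyethyl)-3-(3-methylbut-3-en-1-yl)oxiran-2-yl]methyl acetate
Conditions: TBAF, AcOH (1:1), THF, 0 °C → rt
Reagents that add atoms: none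
Why: Fluoride desilylation buffered with acetic acid frees the primary alcohol without acetate migration or epoxide opening.

Step 8
Reactants: 13 [(2S,3R)-2-(2-hydroxyethyl)-3-(3-methylbut-3-en-1-yl)oxiran-2-yl]methyl acetate
Product: 14 [(2S,3R)-3-(3-methylbut-3-en-1-yl)-2-(2-oxoethyl)oxiran-2-yl]methyl acetate
Conditions: DMP, NaHCO3 (solid buffer), CH2Cl2, 0 °C; used at once
Reagents that add atoms: none
Why: Buffered Dess–Martin oxidation gives the base- and acid-sensitive β,γ-epoxy aldehyde without enolisation, and the stereocentres are not involved.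

Step 9
Reactants: 15 rac-(4E)-hexa-1,4-dien-3-ol
Product: 16 (3S,4E)-hexa-1,4-dien-3-ol (recovered enantiomer)
Conditions: Ti(OiPr)4, D-(−)-DIPT, TBHP (0.6 equiv), 4 Å MS, CH2Cl2, −20 °C
Reagents that add atoms: none
Why: In the Sharpless kinetic resolution with D-(−)-DIPT the (R)-alcohol is epoxidised quickly at its propenyl group, so the (S)-alcohol, which carries the future C6 configuration, is recovered in high ee at about 60 % conversion.

Step 10
Reactants: 16 (3S,4E)-hexa-1,4-dien-3-ol + 17 2-(bromomethyl)prop-2-enoic acid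
Product: 19 (3S,4E)-hexa-1,4-dien-3-yl 2-(bromomethyl)prop-2-enoate, via O-acylisourea 18 (not isolated)
Conditions: DCC, DMAP (5 mol %), CH2Cl2, 0 °C
Reagents that add atoms: none
Why: Steglich esterification acylates the alcohol oxygen, so the C–O stereocentre is retained, and the low temperature and low DMAP loading spare the allylic bromide.

Step 11
Reactants: 19 (3S,4E)-hexa-1,4-dien-3-yl 2-(bromomethyl)prop-2-enoate
Product: 20 (5R)-3-(bromomethyl)-5-[(1E)-prop-1-en-1-yl]furan-2(5H)-one
Conditions: Grubbs II (5 mol %), toluene (0.01 M), 80 °C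
Reagents that add atoms: none
Why: In this ring-closing metathesis the catalyst loads on the terminal vinyl group and closes the five-membered butenolide onto the acrylate, leaving the internal propenyl group and the stereocentre untouched.

Step 12
Reactants: 21 methyl (2Z)-2-methylbut-2-enoate (methyl angelate)
Product: 23 (2Z)-2-methylbut-2-en-1-ol, via (2Z)-2-methylbut-2-enal 22 (not isolated)
Conditions: DIBAL-H (2.2 equiv), Et2O, −78 → 0 °C
Reagents that add atoms: none
Why: DIBAL-H 1,2-reduction gives angelyl alcohol with the Z geometry intact.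

Step 13
Reactants: 23 (2Z)-2-methylbut-2-en-1-ol
Product: 24 [(2R,3S)-2,3-dimethyloxiran-2-yl]methanol
Conditions: Ti(OiPr)4, D-(−)-DET, TBHP, 4 Å MS, CH2Cl2, −20 °C
Reagents that add atoms: tert-butyl hydroperoxide CC(C)(C)OO
Why: Sharpless asymmetric epoxidation with D-(−)-DET delivers oxygen to the face that gives the (2R,3S)-epoxy alcohol, and the Z olefin keeps CH2OH and the 3-methyl group cis.

Step 14
Reactants: 24 [(2R,3S)-2,3-dimethyloxiran-2-yl]methanol
Product: 26 (2S,3S)-2,3-dimethyloxirane-2-carboxylic acid, via epoxy aldehyde 25 (not isolated)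
Conditions: RuCl3·xH2O (2 mol %), NaIO4, MeCN/CCl4/H2O, rt
Reagents that add atoms: water O
Why: Catalytic RuO4 oxidation (Sharpless conditions) takes the epoxy alcohol through the aldehyde hydrate to the acid without touching the oxirane; the descriptor at C2 changes only because the CIP priorities change.

Step 15
Reactants: 14 [(2S,3R)-3-(3-methylbut-3-en-1-yl)-2-(2-oxoethyl)oxiran-2-yl]methyl acetate + 20 (5R)-3-(bromomethyl)-5-[(1E)-prop-1-en-1-yl]furan-2(5H)-one
Product: 28 [(2S,3R)-2-[(2S)-2-hydroxy-2-[(2R,3R)-4-methylidene-5-oxo-2-[(1E)-prop-1-en-1-yl]oxolan-3-yl]ethyl]-3-(3-methylbut-3-en-1-yl)oxiran-2-yl]methyl acetate, via allylzinc bromide 27 (not isolated)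
Conditions: Zn dust, THF/sat. aq NH4Cl, 0 °C → rt
Reagents that add atoms: none
Why: In this Barbier allylation the allylzinc reacts through its ring γ-carbon in a chair Zimmerman–Traxler transition state on the face anti to the propenyl group, which gives the trans lactone (C7 R) and, because the reagent is locked in the E-type geometry, the anti carbinol (C8 S, 8α) that the next step inverts.

Step 16
Reactants: 28 [(2S,3R)-2-[(2S)-2-hydroxy-2-[(2R,3R)-4-methylidene-5-oxo-2-[(1E)-prop-1-en-1-yl]oxolan-3-yl]ethyl]-3-(3-methylbut-3-en-1-yl)oxiran-2-yl]methyl acetate + 26 (2S,3S)-2,3-dimethyloxirane-2-carboxylic acid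
Product: 30 (1R)-2-[(2S,3R)-2-(acetoxymethyl)-3-(3-methylbut-3-en-1-yl)oxiran-2-yl]-1-[(2R,3R)-4-methylidene-5-oxo-2-[(1E)-prop-1-en-1-yl]oxolan-3-yl]ethyl (2S,3S)-2,3-dimethyloxirane-2-carboxylate, via alkoxyphosphonium carboxylate 29 (not isolated)
Conditions: PPh3, DIAD, toluene, 0 °C → rt
Reagents that add atoms: none
Why: In the Mitsunobu reaction the carboxylate of the fairly acidic glycidic acid displaces the alkoxyphosphonium group by SN2, which inverts C8 from S to R (8β) and installs the ester in one operation.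

Step 17
Reactants: 30 (1R)-2-[(2S,3R)-2-(acetoxymethyl)-3-(3-methylbut-3-en-1-yl)oxiran-2-yl]-1-[(2R,3R)-4-methylidene-5-oxo-2-[(1E)-prop-1-en-1-yl]oxolan-3-yl]ethyl (2S,3S)-2,3-dimethyloxirane-2-carboxylate
Product: 31 target CNP0232260.1, (1R,6R,7R,8R,10S)-14-acetoxy-1,10-epoxy-8-[(2S,3S)-2,3-epoxy-2-methylbutanoyloxy]germacra-4(Z),11(13)-dien-12,6-olide
Conditions: Grubbs II (15 mol %, in portions), toluene (1 mM), 80 °C, Ar sparge
Reagents that add atoms: none
Why: Ring-closing metathesis between the propenyl group on C6 and the isopropenyl terminus releases propene and should give the less strained cis (Z) trisubstituted olefin of the ten-membered ring, while the electron-poor α-methylene lactone, the epoxides and the esters are inert to the ruthenium carbene.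

**Compound list**

1 | 4-methylpent-4-en-1-ol | C=C(C)CCCO | starting material
2 | 4-methylpent-4-enal | C=C(C)CCC=O | intermediate
3 | methyl 2-[bis(2,2,2-trifluoroethoxy)phosphoryl]acetate (Still–Gennari reagent) | COC(=O)CP(=O)(OCC(F)(F)F)OCC(F)(F)F | starting material
4 | tert-butyl(2-iodoethoxy)dimethylsilane | CC(C)(C)[Si](C)(C)OCCI | starting material
5 | sodium salt of the carbanion of 3 (not isolated) | [Na+].COC(=O)[CH-]P(=O)(OCC(F)(F)F)OCC(F)(F)F | intermediate
6 | methyl 2-[bis(2,2,2-trifluoroethoxy)phosphoryl]-4-[(tert-butyldimethylsilyl)oxy]butanoate (racemic) | COC(=O)C(CCO[Si](C)(C)C(C)(C)C)P(=O)(OCC(F)(F)F)OCC(F)(F)F | intermediate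
7 | potassium salt of the carbanion of 6 (not isolated) | [K+].COC(=O)[C-](CCO[Si](C)(C)C(C)(C)C)P(=O)(OCC(F)(F)F)OCC(F)(F)F | intermediate
8 | methyl (2Z)-2-[2-[(tert-butyldimethylsilyl)oxy]ethyl]-6-methylhepta-2,6-dienoate | C=C(C)CC/C=C(/CCO[Si](C)(C)C(C)(C)C)C(=O)OC | intermediate
9 | (2Z)-2-[2-[(tert-butyldimethylsilyl)oxy]ethyl]-6-methylhepta-2,6-dienal (not isolated) | C=C(C)CC/C=C(/CCO[Si](C)(C)C(C)(C)C)C=O | intermediate
10 | (2Z)-2-[2-[(tert-butyldimethylsilyl)oxy]ethyl]-6-methylhepta-2,6-dien-1-ol | C=C(C)CC/C=C(/CCO[Si](C)(C)C(C)(C)C)CO | intermediate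
11 | [(2S,3R)-2-[2-[(tert-butyldimethylsilyl)oxy]ethyl]-3-(3-methylbut-3-en-1-yl)oxiran-2-yl]methanol | C=C(C)CC[C@H]1O[C@]1(CO)CCO[Si](C)(C)C(C)(C)C | intermediate
12 | [(2S,3R)-2-[2-[(tert-butyldimethylsilyl)oxy]ethyl]-3-(3-methylbut-3-en-1-yl)oxiran-2-yl]methyl acetate | C=C(C)CC[C@H]1O[C@]1(COC(C)=O)CCO[Si](C)(C)C(C)(C)C | intermediate
13 | [(2S,3R)-2-(2-hydroxyethyl)-3-(3-methylbut-3-en-1-yl)oxiran-2-yl]methyl acetate | C=C(C)CC[C@H]1O[C@]1(COC(C)=O)CCO | intermediate
14 | [(2S,3R)-3-(3-methylbut-3-en-1-yl)-2-(2-oxoethyl)oxiran-2-yl]methyl acetate | C=C(C)CC[C@H]1O[C@]1(COC(C)=O)CC=O | intermediate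
15 | rac-(4E)-hexa-1,4-dien-3-ol | C=CC(O)/C=C/C | starting material
16 | (3S,4E)-hexa-1,4-dien-3-ol | C=C[C@@H](/C=C/C)O | intermediate
17 | 2-(bromomethyl)prop-2-enoic acid | C=C(CBr)C(=O)O | starting material
18 | O-acylisourea from 17 and DCC (not isolated) | C=C(CBr)C(=O)OC(=NC1CCCCC1)NC1CCCCC1 | intermediate
19 | (3S,4E)-hexa-1,4-dien-3-yl 2-(bromomethyl)prop-2-enoate | C=C[C@@H](/C=C/C)OC(=O)C(=C)CBr | intermediate
20 | (5R)-3-(bromomethyl)-5-[(1E)-prop-1-en-1-yl]furan-2(5H)-one | BrCC1=C[C@@H](/C=C/C)OC1=O | intermediate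
21 | methyl (2Z)-2-methylbut-2-enoate (methyl angelate) | C/C=C(/C)C(=O)OC | starting material
22 | (2Z)-2-methylbut-2-enal (not isolated) | C/C=C(/C)C=O | intermediate
23 | (2Z)-2-methylbut-2-en-1-ol | C/C=C(/C)CO | intermediate
24 | [(2R,3S)-2,3-dimethyloxiran-2-yl]methanol | OC[C@@]1(C)O[C@H]1C | intermediate
25 | (2S,3S)-2,3-dimethyloxirane-2-carbaldehyde (not isolated) | O=C[C@@]1(C)O[C@H]1C | intermediate
26 | (2S,3S)-2,3-dimethyloxirane-2-carboxylic acid | OC(=O)[C@@]1(C)O[C@H]1C | intermediate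
27 | allylzinc bromide from 20 (not isolated) | Br[Zn]CC1=C[C@@H](/C=C/C)OC1=O | intermediate
28 | [(2S,3R)-2-[(2S)-2-hydroxy-2-[(2R,3R)-4-methylidene-5-oxo-2-[(1E)-prop-1-en-1-yl]oxolan-3-yl]ethyl]-3-(3-methylbut-3-en-1-yl)oxiran-2-yl]methyl acetate | C=C1C(=O)O[C@H](/C=C/C)[C@H]1[C@@H](O)C[C@@]2(COC(C)=O)O[C@@H]2CCC(C)=C | intermediate
29 | triphenylphosphonium ether of 28 as its (2S,3S)-2,3-dimethyloxirane-2-carboxylate salt (not isolated) | C=C1C(=O)O[C@H](/C=C/C)[C@H]1[C@@H](O[P+](c2ccccc2)(c2ccccc2)c2ccccc2)C[C@@]2(COC(C)=O)O[C@@H]2CCC(C)=C.[O-]C(=O)[C@@]1(C)O[C@H]1C | intermediate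
30 | (1R)-2-[(2S,3R)-2-(acetoxymethyl)-3-(3-methylbut-3-en-1-yl)oxiran-2-yl]-1-[(2R,3R)-4-methylidene-5-oxo-2-[(1E)-prop-1-en-1-yl]oxolan-3-yl]ethyl (2S,3S)-2,3-dimethyloxirane-2-carboxylate | C=C1C(=O)O[C@H](/C=C/C)[C@H]1[C@H](OC(=O)[C@@]2(C)O[C@H]2C)C[C@@]2(COC(C)=O)O[C@@H]2CCC(C)=C | intermediate
31 | CNP0232260.1, (1R,6R,7R,8R,10S)-14-acetoxy-1,10-epoxy-8-[(2S,3S)-2,3-epoxy-2-methylbutanoyloxy]germacra-4(Z),11(13)-dien-12,6-olide | C=C1C(=O)O[C@@H]2/C=C(/C)CC[C@H]3O[C@]3(COC(C)=O)C[C@@H](OC(=O)[C@@]3(C)O[C@H]3C)[C@@H]12 | target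

**Totals**

Total step count: 17.
Longest linear sequence: 10 steps (steps 2–8, then 15–17; equally 1, 3–8, 15–17).

**Three steps most likely to fail**

Step 15 (Barbier coupling). The β,γ-epoxy aldehyde 14 can open by β-elimination and the aqueous zinc conditions may give poor conversion or diastereoselectivity. The fallback sets out from bromide 20 and comes back at alcohol 28. Bromide 20 is borylated (B2pin2, Pd2(dba)3 cat., toluene, 50 °C) to the allylboronate (5R)-5-[(1E)-prop-1-en-1-yl]-3-[(4,4,5,5-tetramethyl-1,3,2-dioxaborolan-2-yl)methyl]furan-2(5H)-one F1. F1 is heated with freshly made 14 in dry toluene (60 °C, then aqueous work-up). This is a metal-free, neutral allylboration through the same closed chair, so it should give the same trans-lactone anti-carbinol 28.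

Step 16 (Mitsunobu inversion at the hindered C8). If displacement fails or elimination dominates, the fallback sets out from alcohol 28 and comes back at ester 30, replacing SN2 inversion by oxidation and reagent-controlled reduction. Compound 28 is oxidised (DMP, NaHCO3, CH2Cl2, 0 °C) to the ketone [(2S,3R)-3-(3-methylbut-3-en-1-yl)-2-[2-[(2R,3S)-4-methylidene-5-oxo-2-[(1E)-prop-1-en-1-yl]oxolan-3-yl]-2-oxoethyl]oxiran-2-yl]methyl acetate F2. F2 is reduced with a CBS oxazaborolidine and catecholborane at −40 °C (catalyst enantiomer chosen by screening) to the 8β-alcohol [(2S,3R)-2-[(2R)-2-hydroxy-2-[(2R,3R)-4-methylidene-5-oxo-2-[(1E)-prop-1-en-1-yl]oxolan-3-yl]ethyl]-3-(3-methylbut-3-en-1-yl)oxiran-2-yl]methyl acetate F3. F3 is acylated with acid 26 with retention (DCC, DMAP, CH2Cl2) to give 30. The risk in this fallback is enolisation of F2 towards C7.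

Step 17 (ten-membered RCM to a trisubstituted Z olefin). If triene 30 does not close or gives the E isomer, the fallback sets out from alcohol 28 and comes back at target 31 by turning the last two steps round. Alcohol 28 is smaller at C8 and can hydrogen-bond to the lactone carbonyl. It is cyclised first (Grubbs II or Hoveyda–Grubbs II, toluene, 1 mM, 80 °C) to the macrocyclic alcohol (1R,6R,7R,8S,10S)-14-acetoxy-1,10-epoxy-8-hydroxygermacra-4(Z),11(13)-dien-12,6-olide F4. The Mitsunobu inversion–esterification with acid 26 (PPh3, DIAD, toluene) is then done on the ring to give 31.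

**Further compounds**

F1 | step 15 | (5R)-5-[(1E)-prop-1-en-1-yl]-3-[(4,4,5,5-tetramethyl-1,3,2-dioxaborolan-2-yl)methyl]furan-2(5H)-one | CC1(C)OB(CC2=C[C@@H](/C=C/C)OC2=O)OC1(C)C
F2 | step 16 | [(2S,3R)-3-(3-methylbut-3-en-1-yl)-2-[2-[(2R,3S)-4-methylidene-5-oxo-2-[(1E)-prop-1-en-1-yl]oxolan-3-yl]-2-oxoethyl]oxiran-2-yl]methyl acetate | C=C1C(=O)O[C@H](/C=C/C)[C@H]1C(=O)C[C@@]2(COC(C)=O)O[C@@H]2CCC(C)=C
F3 | step 16 | [(2S,3R)-2-[(2R)-2-hydroxy-2-[(2R,3R)-4-methylidene-5-oxo-2-[(1E)-prop-1-en-1-yl]oxolan-3-yl]ethyl]-3-(3-methylbut-3-en-1-yl)oxiran-2-yl]methyl acetate | C=C1C(=O)O[C@H](/C=C/C)[C@H]1[C@H](O)C[C@@]2(COC(C)=O)O[C@@H]2CCC(C)=C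
F4 | step 17 | (1R,6R,7R,8S,10S)-14-acetoxy-1,10-epoxy-8-hydroxygermacra-4(Z),11(13)-dien-12,6-olide | C=C1C(=O)O[C@@H]2/C=C(/C)CC[C@H]3O[C@]3(COC(C)=O)C[C@H](O)[C@@H]12
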